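The data come from a simulation with constants of no real substance.

The ratio of J to L charged goes from 0.471 in spring to 1.47 in autumn, so the row of flasks crosses from J in short supply to L in short supply.

in all of them: Z 0.34 mM
- beta: J 0.080 M; L 0.11 M; Q 2.2 mM; run made earlier
- eta: J 0.080 M; L 0.17 M; Q 1.1 mM; run made earlier
- spring: J 0.080 M; L 0.170 M; Q 2.2 mM; time 20 h
- dusk: J 0.12 M; L 0.170 M; Q 2.2 mM; time 20 h
- summer: J 0.15 M; L 0.170 M; Q 2.2 mM; time 20 h
- autumn: J 0.25 M; L 0.170 M; Q 2.2 mM; time 20 h

- beta (time / h: G / %, J / %): 0.500: 16, 52; 1.00: 27, 29; 1.50: 43, 15; 2.50: 60, 3; 4.00: 85, 0; 8.00: 99, 3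
- eta (time / h: G / %, J / %): 0.500: 8, 74; 1.00: 30, 52; 1.50: 46, 35; 2.50: 71, 20; 4.00: 87, 7; 8.00: 98, 3

(each reading ± 2 percentage points)

- [G] at the end for spring, dusk, summer, autumn, in this order
- the shape of the row from first to last (rises all the way / hardly changes / falls, then rises / rises, then falls / falls all the way)

- the earlier runs were read with a standard deviation of 2 percentage points
- steps under discussion: J + Q -> Q + D; Z + D <-> E; L + E -> Z + G
- "hardly changes" means that all values lie within two and a half points (for a concentration: within two and a half percent of the largest)

Take the main step first, Q turning J into D. In beta, J reads 52% at 0.500 h, and in eta, with 1.1 mM Q, it reads 52% at 1.00 h. Read from these two readings, the half-life of J in eta, with half the Q of beta, is twice that in beta; the two runs differ in L as well, but the step from J to D contains no L. With 2.2 mM Q, 20 h is about 40.0 such half-lives, so in this first picture the full charge of J becomes D, and, with D read as G, the row repeats the J charges up to 0.25 M.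

Now add the step that makes G. Each G costs one L, so autumn is capped at 0.170 M, with L as the limiting reagent. The other flasks stay at their J charges.

The remaining question is whether Z can go round often enough. Each Z must turn over 235 times in spring and 500 times in autumn. In beta, G gains 27 percentage points between 0.500 h and 1.50 h, which, divided by the mean c(L), reads as a pseudo-first-order constant of 0.250 h⁻¹. At c(L) = 0.170 M that is 125 h⁻¹ per Z.

The turnover margin is the number of turnovers offered at this opening pace in the given time, divided by the number demanded: 5.00 for autumn and 10.6 for spring, both above one. If the constant read from beta holds in autumn, c(L) there falls exponentially, and this estimate keeps 0.674% of its L and gives 0.169 M G. The return of E to Z + D, the last addition, consumes no L.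

The forecast gives 0.08 M, 0.12 M, 0.15 M and 0.169 M, shape "rises all the way": “The row rises throughout, flattening at the L limit”. Its rate constant times time of 6 stands beside the margin of 5.00 reckoned here.

The flask gives 0.0800 M, 0.120 M, 0.150 M and 0.170 M, shape "rises all the way".

    J + Q → Q + D (k = 0.170 M⁻¹ s⁻¹)
    Z + D ⇌ E (K = 73.0 M⁻¹, k = 33.0 M⁻¹ s⁻¹)
    L + E → Z + G (k = 0.300 M⁻¹ s⁻¹)

Autumn ends at 0.170 M, and the same flask without the wearing away of L gives 0.250 M, while 32.0% of its J stands as D. The return of E changes that G by at most 0.1%. Autumn's margin of 5.00 reckoned 0.674% of its L as left, and the autumn flask keeps 0.17% at 20 h. Spring's margin of 10.6 places half of its turnover at 0.943 h at the opening pace, and in spring the step from L + E to Z + G reaches that mark at 1.27 h.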